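## Analysis of the target

Locants: the labdane half keeps labdane numbers C1–C20 (C17 = exocyclic methylene carbon on C8, C18 = carboxyl carbon on C4, C16 = methyl on C13); the other half carries primed abietane numbers C1′–C20′ (C7′ = formyl carbon on C6′); names of single-half intermediates use the same numbers without primes.

- Target 22 (C40H56O6) is a heterodimer of two C20 diterpenoid units: a labda-8(17),12E-dien-18-oic acid (trans-decalin, rings A and B) and a 6′(7′→8′)abeo-abietane, in which cyclohexane ring A′ is trans-fused to the cyclopentane ring B′ (C5′–C6′–C8′–C9′–C10′) and C7′ sits outside the ring as a formyl group.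
- The halves are joined only by the bonds C15–C8′ and C14–C13′. Together with the former ring C′ (C8′, C9′, C11′–C14′) they form a bicyclo[3.2.1]oct-3-ene-2,8-dione: one-carbon bridge C14′=O, two-carbon bridge C14–C15, three-carbon bridge C9′=C11′(OH)–C12′=O (a diosphenol).
- There are ten stereocentres: C4, C5, C9, C10 in the decalin (trans fusion, axial C19 and C20 methyls cis to each other, equatorial carboxyl, equatorial C9 chain); C5′, C6′, C10′ in the hydrindane (trans fusion, formyl α and cis to H5′); the quaternary bridgeheads C8′ and C13′; and C14.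
- The two-carbon bridge lies on the α face of ring C′, anti to the C20′ methyl; the alkenyl chain on C14 is endo (towards the C9′–C12′ bridge, away from C14′); the C12=C13 alkene is E.
- Sensitive groups: the diosphenol (air, base); the non-enolisable 1,3-diketone C12′/C14′ through quaternary C13′ (retro-Claisen cleavage); the enolisable aldehyde (epimerisation at C6′, ene and aldol reactions); the acid-labile 8(17)-methylene; and the free neopentyl acid.
- The difficulty is to make the two quaternary bridgeheads C8′ and C13′ while joining two hindered C20 units, with control over which alkene reacts, which termini bond, which face is used and which C14 epimer forms, on a product that tolerates neither base nor strong acid.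
- The pattern C8′–C9′–C11′–C12′–C13′ bridged by C14′=O, with OH on C11′ and oxo on C12′, is what a 2-hydroxy-1,4-benzoquinone leaves behind after a [5+2] cycloaddition with an alkene. The plan is built on this feature.

## Retrosynthetic reasoning

**22 ⇒ 15 + 21.** The bonds C15–C8′ and C14–C13′ are cut together. They are the only links between the halves. Cutting them turns ring C′ back into the flat 2-hydroxy-1,4-benzoquinone of 15 and the two-carbon bridge into the terminal vinyl group of diene acid 21; nothing else changes, so no protecting group is needed. The gain is the whole bicyclo[3.2.1]octene, both quaternary bridgeheads, C14 and the diosphenol oxidation pattern in one addition without by-product. The forward step is an acid-promoted [5+2] cycloaddition of the hydroxyquinone. It has to pick the C14=C15 alkene out of three, join C15 to C8′ and C14 to C13′, approach 15 on its α face and place the alkenyl chain endo.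

**21 ⇒ 19 ⇒ 17 ⇒ 16.** In 21 the two terminal methylene carbons C15 and C17 are removed (double Wittig methylenation of keto enal 19, via 20). Then the C12=C13 bond is cut (E-selective Wittig olefination of keto aldehyde 17 with stabilised ylide 18). Compound 17 holds the complete decalin with C4, C5, C9 and C10 in place. It is what remains of levopimaric acid 16 when its homoannular diene is cleaved: C12 becomes the aldehyde, C8 the ketone, and the five ring-C carbons that carry the isopropyl group leave. This is preferred to a de novo decalin synthesis because 16 already has the equatorial C18 carboxyl and axial C19 methyl, the ring A pattern that enolate and radical methods set poorly.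

**15 ⇒ 13.** The hydroxyquinone is traced back to its tris(methyl ether) 13 (ether cleavage, then autoxidation of triphenol 14). Ring C′ thus stays a robust arene until the end of this branch.

**13 ⇒ 11.** The bond C6′–C8′ is cut and C7′–C8′ restored. The formyl-bearing cyclopentane is the product of an oxidative 1,2-aryl shift across the 6,7-alkene of the ordinary abietane 11 (via acetal 12). This turns the 6-5-6 skeleton with its formyl stereocentre into a 6-6-6 abietatetraene, and the migration with inversion at C6′ places the formyl group on the α face.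

**11 ⇒ 10 ⇒ 9.** The styrene double bond is removed (benzylic dehydrogenation). The C4′–C5′ and C9′–C10′ bonds of 10 are then cut: an enantioselective proton-initiated bicyclisation of the achiral homogeranylarene 9 sets C5′ and C10′ (trans) in one step.

**9 ⇒ 6 + 7; 6 ⇒ 5 ⇒ 4 ⇒ 1 + 2.** The C6′–C7′ bond is cut between geranyl bromide 7 and the benzylic Grignard reagent 8 made from chloride 6. The arene pattern comes from 1,2,4-trimethoxybenzene 1: lithiation between two methoxy groups (3), addition to acetone 2, ionic hydrogenation of carbinol 4 to 5, and chloromethylation at the one position that is both ortho and para to methoxy groups.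

## Alternatives that were turned down

**Alternative 1:** the textbook route, one bond at a time by enolate chemistry.
- Disconnection: C14–C13′ (alkylation of the C12′/C14′ 1,3-diketone carbon) and, earlier, C15–C8′ (conjugate addition to the C8′=C9′ enedione).
- Forward key step: intramolecular Tsuji–Trost allylation of C13′ by the C14 allylic carbonate of seco compound A1 with a zerovalent palladium catalyst, after a labdane-derived C15 organometallic has been added to C8′.
- Turned down: the C8′ quaternary centre would have to come from intermolecular conjugate addition of a large organometallic to a tetrasubstituted enedione carbon, with the hydroxyquinone, aldehyde and acid all masked. The π-allyl intermediate can close at C14 or C12 and does not hold the C14 configuration, so neither ring size nor stereocentre is secured. A1 also needs a differentiated C14 oxygen on the diene, which adds many steps.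

**Alternative 2:** [5+2] first on a small diene, chain assembly afterwards.
- Disconnection: C9–C11 of the labdane chain instead of the C40 union.
- Forward key step: the same cycloaddition of 15 with dienyl acetate A2 to give bicycle A3, then allylic substitution of A3 with a C9-metalated decalin acid.
- Turned down: a C9 carbanion next to the 8(17)-alkene is an allyl metal that reacts at C17 and cannot hold the C9 configuration. The substitution would run on a substrate with a diosphenol, an aldehyde and a retro-Claisen-prone diketone. The difficult bond formation moves to after the key step, so convergence is lost with no gain in selectivity.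

**Alternative 3:** Diels–Alder reaction and 1,2-shift.
- Disconnection: C15–C8′ and C14–C12′ (a bicyclo[2.2.2]octenone), then migration of C14 from C12′ to C13′.
- Forward key step: [4+2] cycloaddition of a cyclohexa-2,4-dienone form of ring C′ with the C14=C15 alkene to give A4, then an acid-induced Wagner–Meerwein shift.
- Turned down: the required dienone is a cross-conjugated, quinone-methide-like species that dimerises, and the conjugated diene of 21 would itself act as the 4π partner. The shift needs a cation at C13′ next to the C14′ carbonyl and competes with migration of the other bridges. Two steps and an oxidation-state correction would replace one step.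

Key step: step 12

Assumptions:
- Levopimaric acid 16 is taken as a purchasable pure resin acid (it is also obtainable from pine oleoresin through its amine salt).
- In step 5 the enantiomer of the chiral proton source is the one that leads to the (5S,10S) series; if the sense of induction is opposite, the antipodal ligand is used.
- The 6α-formyl configuration (trans to C4′ on ring B′) is taken to be the thermodynamically preferred epimer, so that acid or base contact does not erode it.

## Route

**Step 1**
Reactants: 1 1,2,4-trimethoxybenzene; 2 acetone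
Product: 4 2-(2,3,6-trimethoxyphenyl)propan-2-ol, via aryllithium 3 (not isolated)
Conditions: n-BuLi, THF, 0 °C to rt; then 2, −78 °C to rt; H2O
Reagents that add atoms: none
Why: Directed ortho-metalation: the proton between the C2 and C4 methoxy groups is the most acidic, so lithiation is regioselective; the aryllithium then adds to acetone.

**Step 2**
Reactants: 4 2-(2,3,6-trimethoxyphenyl)propan-2-ol
Product: 5 2-isopropyl-1,3,4-trimethoxybenzene
Conditions: Et3SiH, CF3CO2H, CH2Cl2, 0 °C to rt
Reagents that add atoms: none
Why: Ionic hydrogenation: acid ionises the tertiary benzylic alcohol and the silane delivers hydride to the cation.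

**Step 3**
Reactants: 5 2-isopropyl-1,3,4-trimethoxybenzene
Product: 6 1-(chloromethyl)-3-isopropyl-2,4,5-trimethoxybenzene
Conditions: (CH2O)n, HCl (gas), AcOH, 0 °C to rt
Reagents that add atoms: formaldehyde (as paraformaldehyde) C=O; hydrogen chloride Cl
Why: Blanc chloromethylation (electrophilic aromatic substitution): of the two free positions only C6 of 5 is both ortho and para to methoxy groups, so the chloromethyl group should enter there; excess formaldehyde and HCl at low temperature suppress diarylmethane formation.

**Step 4**
Reactants: 6 1-(chloromethyl)-3-isopropyl-2,4,5-trimethoxybenzene; 7 geranyl bromide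
Product: 9 1-[(3E)-4,8-dimethylnona-3,7-dien-1-yl]-3-isopropyl-2,4,5-trimethoxybenzene, via benzylic Grignard reagent 8 (not isolated)
Conditions: Mg, THF, 0 °C (slow addition of 6); then 7, −20 °C to rt
Reagents that add atoms: none
Why: Uncatalysed SN2 coupling of a benzylic Grignard reagent with a primary allylic bromide; attack at the γ-carbon would create a quaternary centre and is disfavoured, so the E-alkene is carried over unchanged. Slow addition to magnesium limits Wurtz homocoupling.

**Step 5**
Reactants: 9 1-[(3E)-4,8-dimethylnona-3,7-dien-1-yl]-3-isopropyl-2,4,5-trimethoxybenzene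
Product: 10 (5S,10S)-11,12,14-trimethoxyabieta-8,11,13-triene
Conditions: (R)-3,3′-dichloro-1,1′-bi-2-naphthol·SbCl5 (1:1), CH2Cl2, −78 °C
Reagents that add atoms: none
Why: Enantioselective proton-initiated polyene cyclisation of a homogeranylarene with a Lewis-acid-activated chiral Brønsted acid. The chair–chair transition state gives the trans ring fusion, the arene closes at its only free position (C9), and the face of protonation chosen by the chiral acid sets C5 and C10 together.

**Step 6**
Reactants: 10 (5S,10S)-11,12,14-trimethoxyabieta-8,11,13-triene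
Product: 11 (5S,10S)-11,12,14-trimethoxyabieta-6,8,11,13-tetraene
Conditions: DDQ, 1,4-dioxane (dry), 80 °C
Reagents that add atoms: none
Why: Benzylic hydride abstraction by DDQ at C7, whose cation is stabilised by the ortho (C14) and para (C12) methoxy groups, then loss of H6 gives the styrene. The isopropyl methine lies in the ring plane between two methoxy groups and is not aligned for abstraction; C5 and C10 are untouched.

**Step 7**
Reactants: 11 (5S,10S)-11,12,14-trimethoxyabieta-6,8,11,13-tetraene
Product: 13 (5αH,6βH)-11,12,14-trimethoxy-6(7→8)abeo-abieta-8,11,13-trien-7-al, via dimethyl acetal 12 (not isolated)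
Conditions: PhI(OH)OTs, MeOH, 0 °C to rt; then 1 M HCl, THF, rt
Reagents that add atoms: methanol CO; water O
Why: Oxidative ring contraction of a 1,2-dihydronaphthalene by a trivalent iodine reagent: iodine adds to C6 on the α face (the β face is screened by the axial C19 and C20 methyls), methanol opens at benzylic C7, and the electron-rich aryl carbon C8 migrates from C7 to C6 with inversion, leaving the acetal carbon α (6β-H), trans to C4. Acid hydrolysis in the same flask frees the aldehyde; this epimer is also the one expected at equilibrium.

**Step 8**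
Reactants: 13 (5αH,6βH)-11,12,14-trimethoxy-6(7→8)abeo-abieta-8,11,13-trien-7-al
Product: 15 (5αH,6βH)-12-hydroxy-11,14-dioxo-6(7→8)abeo-abieta-8,12-dien-7-al, via triphenol aldehyde 14 (not isolated)
Conditions: BBr3, CH2Cl2, −78 to 0 °C; then H2O, O2 (air), EtOAc, rt
Reagents that add atoms: none
Why: Boron tribromide cleaves the three aryl methyl ethers; the 1,2,4-trihydroxyarene is oxidised by air to the 2-hydroxy-1,4-benzoquinone on work-up. The aldehyde should survive at low temperature and C6 stays in its preferred α-formyl configuration.

**Step 9**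
Reactants: 16 levopimaric acid [abieta-8(14),12-dien-18-oic acid]
Product: 17 8,12-dioxo-13,14,15,16,17-pentanorlabdan-18-oic acid
Conditions: O3, CH2Cl2/MeOH, −78 °C; then Me2S, −78 °C to rt
Reagents that add atoms: ozone [O-][O+]=O
Why: Exhaustive ozonolysis with reductive work-up: both double bonds of the homoannular diene are cleaved, C12 becomes the aldehyde and C8 the ketone, and C13–C17 leave as a five-carbon keto aldehyde. No stereocentre is touched; C9, now α to the ketone, keeps its equatorial and more stable side chain.

**Step 10**
Reactants: 17 8,12-dioxo-13,14,15,16,17-pentanorlabdan-18-oic acid; 18 2-(triphenylphosphoranylidene)propanal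
Product: 19 (12E)-8,14-dioxo-15,17-dinorlabd-12-en-18-oic acid
Conditions: toluene, 80 °C
Reagents that add atoms: none
Why: Wittig olefination with a formyl-stabilised ylide is selective for the aldehyde over the hindered ketone and gives the E-trisubstituted enal under thermodynamic control. The free carboxylic acid is compatible; such olefinations are commonly run with added carboxylic acid.

**Step 11**
Reactants: 19 (12E)-8,14-dioxo-15,17-dinorlabd-12-en-18-oic acid
Product: 21 trans-ozic acid [(12E)-labda-8(17),12,14-trien-18-oic acid], via dienyl ketone 20 (not isolated)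
Conditions: Ph3PCH3Br, KOt-Bu, THF, 0 °C; then 19, −78 °C to rt, then 50 °C; aq. citric acid
Reagents that add atoms: methyltriphenylphosphonium bromide C[P+](c1ccccc1)(c1ccccc1)c1ccccc1.[Br-]
Why: Double Wittig methylenation: the enal reacts first at low temperature to give the 12E,14-diene, and the C8 ketone gives the 8(17)-methylene on warming; the acid is present as its inert carboxylate. The trisubstituted alkene keeps its E geometry and C9 its equatorial configuration.

**Step 12**
Reactants: 15 (5αH,6βH)-12-hydroxy-11,14-dioxo-6(7→8)abeo-abieta-8,12-dien-7-al; 21 trans-ozic acid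
Product: 22 CNP0256710.1 (target)
Conditions: BF3·OEt2, CH2Cl2, −78 to −30 °C; pH 7 phosphate buffer
Reagents that add atoms: none
Why: This is the acid-promoted [5+2] cycloaddition of a 2-hydroxy-1,4-benzoquinone with an alkene, the reaction type of the perezone-to-pipitzol conversion and of Lewis-acid-promoted additions of 2-alkoxybenzoquinones to styrenes. BF3 chelated between O11′ and O12′ turns C8′–C9′–C11′–C12′–C13′ into an oxygenated pentadienyl cation bridged by the C14′ carbonyl; C15, the most nucleophilic and least hindered diene carbon, attacks the enone β-carbon C8′, and the resulting C12–C14 allyl cation is closed at C14 by the enol carbon C13′. This second bond closes the cyclopentanone C8′–C14′–C13′–C14–C15 in a 5-(enolexo)-exo-trig mode and at the same time the seven-membered ring C8′–C9′–C11′–C12′–C13′–C14–C15 in a 7-(enolendo)-exo-trig mode; loss of the proton from O12′ leaves the C12′ ketone and the C11′ enol of the target. C8′ is set by approach anti to the axial C20′ methyl, which sits over C9′/C11′ where the diene must stack (α face); C13′ follows from C8′ because the two-carbon bridge can only span one face; C14 is set by the endo arrangement, in which the allyl cation lies under the electron-rich O–C11′=C9′ unit and away from the isopropyl group and the C14′ carbonyl. The 12E geometry should be kept because the allyl cation is captured faster than it rotates. Chemoselectivity for the C14=C15 vinyl group over the 8(17)-methylene rests on allyl-cation stabilisation, and [5+2] closure is preferred over [4+2] closure at C9′ because C9′ is fully substituted and neopentyl next to C10′. The regiochemistry (C15 to C8′, C14 to C13′) follows from the polarity of the termini: C8′ is electrophilic, C13′ nucleophilic once the first bond exists.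

## Compound list

1 | 1,2,4-trimethoxybenzene | COc1ccc(OC)c(OC)c1 | starting material
2 | acetone | CC(C)=O | starting material
3 | (2,3,6-trimethoxyphenyl)lithium | COc1ccc(OC)c([Li])c1OC | intermediate (not isolated)
4 | 2-(2,3,6-trimethoxyphenyl)propan-2-ol | COc1ccc(OC)c(C(C)(C)O)c1OC | intermediate
5 | 2-isopropyl-1,3,4-trimethoxybenzene | COc1ccc(OC)c(C(C)C)c1OC | intermediate
6 | 1-(chloromethyl)-3-isopropyl-2,4,5-trimethoxybenzene | COc1cc(CCl)c(OC)c(C(C)C)c1OC | intermediate
7 | geranyl bromide, (2E)-1-bromo-3,7-dimethylocta-2,6-diene | CC(C)=CCC/C(C)=C/CBr | starting material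
8 | (3-isopropyl-2,4,5-trimethoxybenzyl)magnesium chloride | COc1cc(C[Mg]Cl)c(OC)c(C(C)C)c1OC | intermediate (not isolated)
9 | 1-[(3E)-4,8-dimethylnona-3,7-dien-1-yl]-3-isopropyl-2,4,5-trimethoxybenzene | COc1cc(CC/C=C(\C)CCC=C(C)C)c(OC)c(C(C)C)c1OC | intermediate
10 | (5S,10S)-11,12,14-trimethoxyabieta-8,11,13-triene | COc1c(OC)c(C(C)C)c(OC)c2c1[C@@]1(C)CCCC(C)(C)[C@@H]1CC2 | intermediate
11 | (5S,10S)-11,12,14-trimethoxyabieta-6,8,11,13-tetraene | COc1c(OC)c(C(C)C)c(OC)c2c1[C@@]1(C)CCCC(C)(C)[C@@H]1C=C2 | intermediate
12 | (5αH,6βH)-7,7,11,12,14-pentamethoxy-6(7→8)abeo-abieta-8,11,13-triene (dimethyl acetal) | COc1c(OC)c(C(C)C)c(OC)c2c1[C@@]1(C)CCCC(C)(C)[C@@H]1[C@H]2C(OC)OC | intermediate (not isolated)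
13 | (5αH,6βH)-11,12,14-trimethoxy-6(7→8)abeo-abieta-8,11,13-trien-7-al | COc1c(OC)c(C(C)C)c(OC)c2c1[C@@]1(C)CCCC(C)(C)[C@@H]1[C@H]2C=O | intermediate
14 | (5αH,6βH)-11,12,14-trihydroxy-6(7→8)abeo-abieta-8,11,13-trien-7-al | Oc1c(O)c(C(C)C)c(O)c2c1[C@@]1(C)CCCC(C)(C)[C@@H]1[C@H]2C=O | intermediate (not isolated)
15 | (5αH,6βH)-12-hydroxy-11,14-dioxo-6(7→8)abeo-abieta-8,12-dien-7-al | O=C1C(O)=C(C(C)C)C(=O)C2=C1[C@@]1(C)CCCC(C)(C)[C@@H]1[C@H]2C=O | intermediate
16 | levopimaric acid, abieta-8(14),12-dien-18-oic acid | CC(C)C1=CC[C@H]2C(=C1)CC[C@@H]1[C@]2(C)CCC[C@@]1(C)C(=O)O | starting material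
17 | 8,12-dioxo-13,14,15,16,17-pentanorlabdan-18-oic acid | O=CC[C@H]1C(=O)CC[C@@H]2[C@]1(C)CCC[C@@]2(C)C(=O)O | intermediate
18 | 2-(triphenylphosphoranylidene)propanal | CC(C=O)=P(c1ccccc1)(c1ccccc1)c1ccccc1 | starting material
19 | (12E)-8,14-dioxo-15,17-dinorlabd-12-en-18-oic acid | O=C/C(C)=C/C[C@H]1C(=O)CC[C@@H]2[C@]1(C)CCC[C@@]2(C)C(=O)O | intermediate
20 | (12E)-8-oxo-17-norlabda-12,14-dien-18-oic acid | C=C/C(C)=C/C[C@H]1C(=O)CC[C@@H]2[C@]1(C)CCC[C@@]2(C)C(=O)O | intermediate (not isolated)
21 | trans-ozic acid, (12E)-labda-8(17),12,14-trien-18-oic acid | C=C/C(C)=C/C[C@H]1C(=C)CC[C@@H]2[C@]1(C)CCC[C@@]2(C)C(=O)O | intermediate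
22 | CNP0256710.1: (12E)-labda-8(17),12-dien-18-oic acid joined through C15–C8′ and C14–C13′ to 11′-hydroxy-12′,14′-dioxo-6′(7′→8′)abeo-abiet-9′(11′)-en-7′-al | C=C1CC[C@@H]2[C@](C)(CCC[C@@]2(C)C(=O)O)[C@H]1C/C=C(\C)[C@@H]1C[C@@]23C(=O)[C@]1(C(C)C)C(=O)C(O)=C2[C@@]1(C)CCCC(C)(C)[C@@H]1[C@H]3C=O | target

## Step count and least certain steps

Total step count: 12. Longest linear sequence: 9 steps (steps 1–8, then step 12). The second branch has 3 steps (9–11) before the union.

**Step 12 (key step).** Most likely to go wrong:
- diversion of the cation into other bond-forming modes: closure at C9′, which amounts to Diels–Alder addition of the diene, or attack by the 8(17)-methylene;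
- Lewis-acid-induced ene or Prins capture of the free formyl group by the labdane alkenes, because the aldehyde is activated by the same promoter;
- erosion of facial or endo selectivity.

The fallback removes the aldehyde from the cycloaddition. It sets out from 13. Reduction (NaBH4, MeOH, 0 °C) should give the primary alcohol (5αH,6βH)-11,12,14-trimethoxy-6(7→8)abeo-abieta-8,11,13-trien-7-ol F1. Acetylation (Ac2O, pyridine, DMAP) gives the acetate F2. Ether cleavage and autoxidation as in step 8 (BBr3, CH2Cl2, −78 to 0 °C; air) give the hydroxyquinone acetate F3. The [5+2] cycloaddition of F3 with 21 (BF3·OEt2, CH2Cl2, −78 to −30 °C) gives the 7′-acetoxy adduct F4. Neutral deacetylation (Me3SnOH, 1,2-dichloroethane, 60 °C) gives the 7′-alcohol F5. Parikh–Doering oxidation (SO3·pyridine, DMSO, i-Pr2NEt, CH2Cl2, 0 °C) returns to the route at 22.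

**Step 5.** Most likely to go wrong: low enantioselectivity or incomplete bicyclisation, because the Lewis-basic trimethoxyarene can bind the antimony acid and the ring must close at a position ortho to a methoxy group. The fallback replaces reagent control by a stereocentre in the substrate. It sets out from 9. Shi epoxidation of the terminal alkene (fructose-derived ketone of the enantiomer that gives the S epoxide, KHSO5, K2CO3, MeCN/H2O, 0 °C, partial conversion) gives the (S)-epoxide F6. Epoxide-initiated cation–olefin cyclisation (MeAlCl2, CH2Cl2, −90 °C) gives (3S,5R,10S)-3-hydroxy-11,12,14-trimethoxyabieta-8,11,13-triene F7. Xanthate formation (NaH, CS2, MeI, THF) gives F8. Barton–McCombie deoxygenation (Bu3SnH, AIBN, toluene, 110 °C) returns to the route at 10.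

**Step 7.** Most likely to go wrong: oxidation of the electron-rich arene by the iodine reagent, or simple solvolytic 1,2-addition across the styrene without the aryl shift. The fallback is a pinacol-type contraction. It sets out from 11. Dihydroxylation from the α face (OsO4 cat., NMO, acetone/H2O) gives 6α,7α-dihydroxy-11,12,14-trimethoxyabieta-8,11,13-triene F9. Ionisation of the benzylic C7 hydroxyl (BF3·OEt2, CH2Cl2, −20 °C) with 1,2-shift of C5 contracts the ring to the same formyl-substituted cyclopentane, which returns to the route at 13 after equilibration of the formyl epimers.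

**Step 8.** Most likely to go wrong: enolisation-driven side reactions of the α-aryl aldehyde under the strong Lewis acid, and over-oxidation during autoxidation. The fallback uses oxidative instead of Lewis-acidic demethylation. It sets out from 13. (NH4)2Ce(NO3)6 in MeCN/H2O at 0 °C oxidises the para-dimethoxy pair to (5αH,6βH)-12-methoxy-11,14-dioxo-6(7→8)abeo-abieta-8,12-dien-7-al F10. Hydrolysis of this vinylogous ester (2 M H2SO4, THF, 40 °C) returns to the route at 15.

## Further compounds

F1 | step 12 | (5αH,6βH)-11,12,14-trimethoxy-6(7→8)abeo-abieta-8,11,13-trien-7-ol | COc1c(OC)c(C(C)C)c(OC)c2c1[C@@]1(C)CCCC(C)(C)[C@@H]1[C@H]2CO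
F2 | step 12 | (5αH,6βH)-7-acetoxy-11,12,14-trimethoxy-6(7→8)abeo-abieta-8,11,13-triene | COc1c(OC)c(C(C)C)c(OC)c2c1[C@@]1(C)CCCC(C)(C)[C@@H]1[C@H]2COC(C)=O
F3 | step 12 | (5αH,6βH)-7-acetoxy-12-hydroxy-6(7→8)abeo-abieta-8,12-diene-11,14-dione | O=C1C(O)=C(C(C)C)C(=O)C2=C1[C@@]1(C)CCCC(C)(C)[C@@H]1[C@H]2COC(C)=O
F4 | step 12 | 7′-acetoxy-7′-deoxo analogue of 22 | C=C1CC[C@@H]2[C@](C)(CCC[C@@]2(C)C(=O)O)[C@H]1C/C=C(\C)[C@@H]1C[C@@]23C(=O)[C@]1(C(C)C)C(=O)C(O)=C2[C@@]1(C)CCCC(C)(C)[C@@H]1[C@H]3COC(C)=O
F5 | step 12 | 7′-hydroxy-7′-deoxo analogue of 22 | C=C1CC[C@@H]2[C@](C)(CCC[C@@]2(C)C(=O)O)[C@H]1C/C=C(\C)[C@@H]1C[C@@]23C(=O)[C@]1(C(C)C)C(=O)C(O)=C2[C@@]1(C)CCCC(C)(C)[C@@H]1[C@H]3CO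
F6 | step 5 | (3S)-3-[(3E)-6-(3-isopropyl-2,4,5-trimethoxyphenyl)-3-methylhex-3-en-1-yl]-2,2-dimethyloxirane | COc1cc(CC/C=C(\C)CC[C@@H]2OC2(C)C)c(OC)c(C(C)C)c1OC
F7 | step 5 | (3S,5R,10S)-3-hydroxy-11,12,14-trimethoxyabieta-8,11,13-triene | COc1c(OC)c(C(C)C)c(OC)c2c1[C@@]1(C)CC[C@H](O)C(C)(C)[C@@H]1CC2
F8 | step 5 | O-[(3S,5R,10S)-11,12,14-trimethoxyabieta-8,11,13-trien-3-yl] S-methyl dithiocarbonate | COc1c(OC)c(C(C)C)c(OC)c2c1[C@@]1(C)CC[C@H](OC(=S)SC)C(C)(C)[C@@H]1CC2
F9 | step 7 | 6α,7α-dihydroxy-11,12,14-trimethoxyabieta-8,11,13-triene | COc1c(OC)c(C(C)C)c(OC)c2c1[C@@]1(C)CCCC(C)(C)[C@@H]1[C@@H](O)[C@H]2O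
F10 | step 8 | (5αH,6βH)-12-methoxy-11,14-dioxo-6(7→8)abeo-abieta-8,12-dien-7-al | O=C1C(OC)=C(C(C)C)C(=O)C2=C1[C@@]1(C)CCCC(C)(C)[C@@H]1[C@H]2C=O
A1 | alternative 1 | seco compound with C15–C8′ bond and C14 methyl carbonate (C14 and C13′ unassigned) | C=C1CC[C@@H]2[C@](C)(CCC[C@@]2(C)C(=O)O)[C@H]1C/C=C(\C)C(OC(=O)OC)C[C@@]12C(=O)C(C(C)C)C(=O)C(O)=C1[C@@]1(C)CCCC(C)(C)[C@@H]1[C@H]2C=O
A2 | alternative 2 | (2E)-3-methylpenta-2,4-dien-1-yl acetate | CC(=O)OC/C=C(\C)C=C
A3 | alternative 2 | [5+2] adduct of 15 with A2 | CC(=O)OC/C=C(\C)[C@@H]1C[C@@]23C(=O)[C@]1(C(C)C)C(=O)C(O)=C2[C@@]1(C)CCCC(C)(C)[C@@H]1[C@H]3C=O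
A4 | alternative 3 | bicyclo[2.2.2]octenone Diels–Alder adduct with C14 on C12′ (C14 and C12′ unassigned) | C=C1CC[C@@H]2[C@](C)(CCC[C@@]2(C)C(=O)O)[C@H]1C/C=C(\C)C1C[C@@]23C(=O)C(=C(C)C)C1(OC)C(OC)=C2[C@@]1(C)CCCC(C)(C)[C@@H]1[C@H]3C=O
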